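**Retrosynthetic overview**

1. The pyran ring is closed last. The 2H-chromene is cut at the aryl C8a–O1 bond (intramolecular Pd-catalysed etherification of a (Z)-alkenyl tertiary alcohol) and at C4–C4a (Sonogashira coupling of a tertiary propargylic alcohol with an aryl iodide, then Lindlar reduction). The C2 stereocentre is therefore a carbinol whose C–O bond is never broken.
2. The propargylic carbinol comes from a primary pinacol boronate and an (R)-propargylic carbamate by stereospecific lithiation–borylation and oxidation. The boronate comes from a vinyl group by anti-Markovnikov hydroboration.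
3. The cyclohexane ring is made first, by a 6-exo Mizoroki–Heck cyclisation of an acyclic alkenyl triflate that forms the ring bond C1'–C2' between the quaternary carbon and the methylidene-bearing carbon. The triflate is assembled from an Evans allylation product, (Z)-2-bromobut-2-ene and MeMgBr.
4. Enabling feature: in the cyclohexane ring the quaternary C1' (CH3, CH2CH2 chain) is bonded directly to the sp2 carbon C2' (exocyclic C=CH2), and C2' carries the C3' methyl stereocentre on its other side. C2'(=CH2)–C1'(CH3)(two-carbon chain) is the retron of an alkenylpalladium addition to a (Z)-trisubstituted alkene followed by β-hydride elimination to a vinyl group, and C3' can steer the new centre.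
5. Ring order: cyclohexane (step 6), then the pyran ring of the chromene (step 16). The benzene ring comes from 5-bromo-2,4-dimethoxybenzaldehyde.

Key step: step 6

Assumption: in step 9 the lithiated propargylic carbamate is taken to be borylated with retention and the 1,2-shift to invert the carbon centre, as is usual for secondary carbamates; the (R)-carbamate is chosen on that basis (the (S)-carbamate would be used if borylation went with inversion).

**Route**

Step 1
Reactants: 1 (4S)-4-benzyl-3-propanoyl-1,3-oxazolidin-2-one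
Product: 3 (4S)-4-benzyl-3-[(2R)-2-methylpent-4-enoyl]-1,3-oxazolidin-2-one, via sodium enolate 2 (not isolated)
Conditions: NaN(SiMe3)2, THF, −78 °C; then allyl iodide, −78 → −40 °C
Reagents that add atoms: allyl iodide (3-iodoprop-1-ene), C=CCI
Why: Evans asymmetric alkylation, in which the chelated sodium (Z)-enolate is allylated on the face opposite the benzyl group of the auxiliary and so sets the (2R) methyl-bearing centre.

Step 2
Reactants: 3 (4S)-4-benzyl-3-[(2R)-2-methylpent-4-enoyl]-1,3-oxazolidin-2-one
Product: 4 (2R)-N-methoxy-N,2-dimethylpent-4-enamide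
Conditions: Me(MeO)NH·HCl, AlMe3, CH2Cl2, 0 °C → rt
Reagents that add atoms: N,O-dimethylhydroxylamine hydrochloride, CNOC.Cl
Why: The aluminium amide formed in the flask attacks the exocyclic imide carbonyl (Weinreb amide formation by transamidation) and releases the auxiliary without touching the α-stereocentre.

Step 3
Reactants: 4 (2R)-N-methoxy-N,2-dimethylpent-4-enamide; 5 (2Z)-2-bromobut-2-ene
Product: 7 (2R,6Z)-N-methoxy-N,2,6-trimethyloct-6-enamide, via alkylborane 6 (not isolated)
Conditions: 9-BBN, THF, 0 °C → rt; then 5, PdCl2(dppf) (dppf = 1,1'-bis(diphenylphosphino)ferrocene), AsPh3, Cs2CO3, DMF/H2O, 50 °C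
Reagents that add atoms: none
Why: Anti-Markovnikov hydroboration of the terminal alkene followed by B-alkyl Suzuki–Miyaura coupling, which keeps the geometry of the alkenyl bromide and so should give the (Z)-trisubstituted alkene.

Step 4
Reactants: 7 (2R,6Z)-N-methoxy-N,2,6-trimethyloct-6-enamide
Product: 9 (3R,7Z)-3,7-dimethylnon-7-en-2-one, via magnesium hemiaminal 8 (not isolated)
Conditions: MeMgBr, THF, 0 °C; then H2O
Reagents that add atoms: methylmagnesium bromide, C[Mg]Br
Why: Weinreb ketone synthesis, in which the chelated tetrahedral adduct prevents over-addition and collapses to the methyl ketone on work-up without epimerisation.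

Step 5
Reactants: 9 (3R,7Z)-3,7-dimethylnon-7-en-2-one
Product: 11 (3R,7Z)-3,7-dimethylnona-1,7-dien-2-yl trifluoromethanesulfonate, via potassium enolate 10 (not isolated)
Conditions: KN(SiMe3)2, THF, −78 °C; then PhNTf2, −78 → 0 °C
Reagents that add atoms: N-phenylbis(trifluoromethanesulfonimide), O=S(=O)(N(c1ccccc1)S(=O)(=O)C(F)(F)F)C(F)(F)F
Why: Kinetic deprotonation of the methyl group by the hindered base and O-sulfonylation of the less substituted enolate should give the terminal alkenyl triflate and leave the α-stereocentre untouched.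

Step 6
Reactants: 11 (3R,7Z)-3,7-dimethylnona-1,7-dien-2-yl trifluoromethanesulfonate
Product: 12 (1R,3R)-1-ethenyl-1,3-dimethyl-2-methylidenecyclohexane
Conditions: Pd(OAc)2 (10 mol %), Ph2P(CH2)3PPh2 (12 mol %), K2CO3, toluene, 80 °C
Reagents that add atoms: none
Why: Oxidative addition of zerovalent palladium into the alkenyl triflate gives a cationic alkenylpalladium species, which adds syn across the (Z)-trisubstituted alkene to form the bond between the future methylidene carbon C2 and the quaternary carbon C1, and syn β-hydride elimination toward the terminal methyl group then releases the vinyl group. The closest known reaction type is the intramolecular Mizoroki–Heck cyclisation of aryl or alkenyl triflates onto trisubstituted alkenes that builds all-carbon quaternary centres. The cyclohexane ring is closed in the 6-exo-trig mode. The new quaternary centre C1 is controlled by the C3 methyl stereocentre together with the (Z) alkene geometry: in the chair-like, eclipsed insertion transition state the C3 methyl sits equatorial, and the alkene methyl that is cis to the tether would clash with the axial ring hydrogens if the palladium-bearing carbon were axial, so that carbon (the future vinyl group) should take the equatorial site, cis to the C3 methyl. The step needs exo over 7-endo regioselectivity, secured by the three-carbon tether, and one direction of β-hydride elimination, secured by the quaternary carbon that leaves hydrogens only on the methyl group; K2CO3 takes up the palladium hydride before it can move the exocyclic double bond.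

Step 7
Reactants: 12 (1R,3R)-1-ethenyl-1,3-dimethyl-2-methylidenecyclohexane
Product: 13 2-{2-[(1S,3R)-1,3-dimethyl-2-methylidenecyclohexyl]ethyl}-4,4,5,5-tetramethyl-1,3,2-dioxaborolane
Conditions: pinacolborane, [IrCl(cod)]2 (cod = cycloocta-1,5-diene, 1.5 mol %), Ph2PCH2PPh2 (3 mol %), CH2Cl2, rt
Reagents that add atoms: pinacolborane (4,4,5,5-tetramethyl-1,3,2-dioxaborolane), [H]B1OC(C)(C)C(C)(C)O1
Why: Iridium-catalysed anti-Markovnikov hydroboration is selective for the monosubstituted vinyl group over the hindered 1,1-disubstituted exocyclic alkene (the descriptor at C1 changes only because boron lowers the priority of the chain).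

Step 8
Reactants: 14 (2R)-4-(trimethylsilyl)but-3-yn-2-ol
Product: 15 (2R)-4-(trimethylsilyl)but-3-yn-2-yl N,N-di(propan-2-yl)carbamate
Conditions: iPr2NCOCl, Et3N, CH2Cl2, reflux
Reagents that add atoms: N,N-di(propan-2-yl)carbamoyl chloride, CC(C)N(C(C)C)C(=O)Cl
Why: O-Carbamoylation of the secondary propargylic alcohol does not involve the stereocentre, so the (R) configuration is kept.

Step 9
Reactants: 15 (2R)-4-(trimethylsilyl)but-3-yn-2-yl N,N-di(propan-2-yl)carbamate; 13 2-{2-[(1S,3R)-1,3-dimethyl-2-methylidenecyclohexyl]ethyl}-4,4,5,5-tetramethyl-1,3,2-dioxaborolane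
Product: 18 2-[(3R)-5-[(1R,3R)-1,3-dimethyl-2-methylidenecyclohexyl]-3-methyl-1-(trimethylsilyl)pent-1-yn-3-yl]-4,4,5,5-tetramethyl-1,3,2-dioxaborolane, via lithiated carbamate 16 (not isolated), via boron ate complex 17 (not isolated)
Conditions: s-BuLi, TMEDA, Et2O, −78 °C; then 13, −78 → 35 °C
Reagents that add atoms: none
Why: Lithiation–borylation, in which α-deprotonation of the carbamate and formation of the boron ate complex go with retention and the 1,2-metallate shift with loss of carbamate inverts the carbon, so that the new fully substituted centre is set by the carbamate stereocentre.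

Step 10
Reactants: 18 2-[(3R)-5-[(1R,3R)-1,3-dimethyl-2-methylidenecyclohexyl]-3-methyl-1-(trimethylsilyl)pent-1-yn-3-yl]-4,4,5,5-tetramethyl-1,3,2-dioxaborolane
Product: 20 (3S)-5-[(1R,3R)-1,3-dimethyl-2-methylidenecyclohexyl]-3-methylpent-1-yn-3-ol, via silylated alkynol 19 (not isolated)
Conditions: H2O2 (30 % aq.), NaOH (2 M aq.), THF, 0 °C → rt; then K2CO3 (cat.), MeOH, rt
Reagents that add atoms: hydrogen peroxide, OO
Why: Oxidation of the C–B bond by alkaline hydrogen peroxide goes with retention of configuration, and base-mediated methanolysis then removes the alkynyl silyl group.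

Step 11
Reactants: 21 5-bromo-2,4-dimethoxybenzaldehyde
Product: 23 5-bromo-2,4-dimethoxyphenol, via aryl formate 22 (not isolated)
Conditions: mCPBA, CH2Cl2, rt; then K2CO3 (cat.), MeOH, rt
Reagents that add atoms: 3-chloroperoxybenzoic acid, OOC(=O)c1cccc(Cl)c1
Why: Dakin-type Baeyer–Villiger oxidation, in which the electron-rich aryl group migrates to oxygen and the formate is cleaved by methanolysis.

Step 12
Reactants: 23 5-bromo-2,4-dimethoxyphenol
Product: 24 3-bromo-2-iodo-4,6-dimethoxyphenol
Conditions: I2, NaHCO3, THF/H2O, 0 °C → rt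
Reagents that add atoms: iodine, II
Why: Electrophilic aromatic iodination of the phenoxide should go to the only free position ortho to the oxygen, the para position being blocked, as in the classical iodination of vanillin.

Step 13
Reactants: 24 3-bromo-2-iodo-4,6-dimethoxyphenol
Product: 25 (3-bromo-2-iodo-4,6-dimethoxyphenoxy)tri(propan-2-yl)silane
Conditions: iPr3SiOTf, 2,6-lutidine, CH2Cl2, 0 °C → rt
Reagents that add atoms: tri(propan-2-yl)silyl trifluoromethanesulfonate, CC(C)[Si](OS(=O)(=O)C(F)(F)F)(C(C)C)C(C)C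
Why: Silylation of the hindered phenol with the silyl triflate gives a base-stable ether that fluoride can remove at the end without acid.

Step 14
Reactants: 20 (3S)-5-[(1R,3R)-1,3-dimethyl-2-methylidenecyclohexyl]-3-methylpent-1-yn-3-ol; 25 (3-bromo-2-iodo-4,6-dimethoxyphenoxy)tri(propan-2-yl)silane
Product: 26 (3S)-1-{2-bromo-3,5-dimethoxy-6-[tri(propan-2-yl)silyloxy]phenyl}-5-[(1R,3R)-1,3-dimethyl-2-methylidenecyclohexyl]-3-methylpent-1-yn-3-ol
Conditions: PdCl2(PPh3)2 (5 mol %), CuI (10 mol %), Et3N, THF, 50 °C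
Reagents that add atoms: none
Why: Sonogashira coupling is chemoselective for the C–I bond over the C–Br bond and tolerates the free tertiary alcohol.

Step 15
Reactants: 26 (3S)-1-{2-bromo-3,5-dimethoxy-6-[tri(propan-2-yl)silyloxy]phenyl}-5-[(1R,3R)-1,3-dimethyl-2-methylidenecyclohexyl]-3-methylpent-1-yn-3-ol
Product: 27 (1Z,3S)-1-{2-bromo-3,5-dimethoxy-6-[tri(propan-2-yl)silyloxy]phenyl}-5-[(1R,3R)-1,3-dimethyl-2-methylidenecyclohexyl]-3-methylpent-1-en-3-ol
Conditions: H2 (1 atm), Pd/CaCO3 poisoned with Pb(OAc)2 (Lindlar catalyst), quinoline, EtOAc, rt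
Reagents that add atoms: none
Why: Lindlar semihydrogenation adds hydrogen syn to the alkyne and should give the (Z)-alkene needed for ring closure while leaving the aryl bromide and the hindered 1,1-disubstituted alkene intact.

Step 16
Reactants: 27 (1Z,3S)-1-{2-bromo-3,5-dimethoxy-6-[tri(propan-2-yl)silyloxy]phenyl}-5-[(1R,3R)-1,3-dimethyl-2-methylidenecyclohexyl]-3-methylpent-1-en-3-ol
Product: 28 {[(2S)-2-{2-[(1R,3R)-1,3-dimethyl-2-methylidenecyclohexyl]ethyl}-6,8-dimethoxy-2-methyl-2H-chromen-5-yl]oxy}tri(propan-2-yl)silane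
Conditions: Pd(OAc)2 (5 mol %), 2-(di-tert-butylphosphino)-1,1'-binaphthyl (7 mol %), Cs2CO3, toluene, 80 °C
Reagents that add atoms: none
Why: Intramolecular palladium-catalysed C–O coupling (Buchwald–Hartwig-type etherification) of the tertiary alkoxide, which has no hydrogen on the carbinol carbon, closes the pyran ring at the aryl carbon, so the carbinol C–O bond and its stereocentre are untouched.

Step 17
Reactants: 28 {[(2S)-2-{2-[(1R,3R)-1,3-dimethyl-2-methylidenecyclohexyl]ethyl}-6,8-dimethoxy-2-methyl-2H-chromen-5-yl]oxy}tri(propan-2-yl)silane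
Product: 29 metachromin B, (2S)-2-{2-[(1R,3R)-1,3-dimethyl-2-methylidenecyclohexyl]ethyl}-6,8-dimethoxy-2-methyl-2H-chromen-5-ol
Conditions: Bu4NF, AcOH, THF, 0 °C
Reagents that add atoms: none
Why: Buffered fluoride cleaves the aryl silyl ether under non-acidic conditions, which avoids ionisation of the tertiary allylic aryl ether at C2.

**Compound list**

1 | (4S)-4-benzyl-3-propanoyl-1,3-oxazolidin-2-one | CCC(=O)N1[C@@H](Cc2ccccc2)COC1=O | starting material
2 | sodium (1Z)-1-[(4S)-4-benzyl-2-oxo-1,3-oxazolidin-3-yl]prop-1-en-1-olate | C/C=C(\[O-])N1[C@@H](Cc2ccccc2)COC1=O.[Na+] | intermediate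
3 | (4S)-4-benzyl-3-[(2R)-2-methylpent-4-enoyl]-1,3-oxazolidin-2-one | C=CC[C@@H](C)C(=O)N1[C@@H](Cc2ccccc2)COC1=O | intermediate
4 | (2R)-N-methoxy-N,2-dimethylpent-4-enamide | C=CC[C@@H](C)C(=O)N(C)OC | intermediate
5 | (2Z)-2-bromobut-2-ene | C/C=C(/C)Br | starting material
6 | (2R)-5-(9-borabicyclo[3.3.1]nonan-9-yl)-N-methoxy-N,2-dimethylpentanamide | CON(C)C(=O)[C@H](C)CCCB1C2CCCC1CCC2 | intermediate
7 | (2R,6Z)-N-methoxy-N,2,6-trimethyloct-6-enamide | C/C=C(/C)CCC[C@@H](C)C(=O)N(C)OC | intermediate
8 | bromomagnesium (3R,7Z)-2-[methoxy(methyl)amino]-3,7-dimethylnon-7-en-2-olate | C/C=C(/C)CCC[C@@H](C)C(C)(O[Mg]Br)N(C)OC | intermediate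
9 | (3R,7Z)-3,7-dimethylnon-7-en-2-one | C/C=C(/C)CCC[C@@H](C)C(C)=O | intermediate
10 | potassium (3R,7Z)-3,7-dimethylnona-1,7-dien-2-olate | C/C=C(/C)CCC[C@@H](C)C(=C)[O-].[K+] | intermediate
11 | (3R,7Z)-3,7-dimethylnona-1,7-dien-2-yl trifluoromethanesulfonate | C/C=C(/C)CCC[C@@H](C)C(=C)OS(=O)(=O)C(F)(F)F | intermediate
12 | (1R,3R)-1-ethenyl-1,3-dimethyl-2-methylidenecyclohexane | C=C1[C@H](C)CCC[C@]1(C)C=C | intermediate
13 | 2-{2-[(1S,3R)-1,3-dimethyl-2-methylidenecyclohexyl]ethyl}-4,4,5,5-tetramethyl-1,3,2-dioxaborolane | C=C1[C@H](C)CCC[C@]1(C)CCB1OC(C)(C)C(C)(C)O1 | intermediate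
14 | (2R)-4-(trimethylsilyl)but-3-yn-2-ol | C[C@@H](O)C#C[Si](C)(C)C | starting material
15 | (2R)-4-(trimethylsilyl)but-3-yn-2-yl N,N-di(propan-2-yl)carbamate | C[C@@H](OC(=O)N(C(C)C)C(C)C)C#C[Si](C)(C)C | intermediate
16 | 2-lithio-4-(trimethylsilyl)but-3-yn-2-yl N,N-di(propan-2-yl)carbamate (lithium in the place of the C2 hydrogen of 15) | C[C@@]([Li])(OC(=O)N(C(C)C)C(C)C)C#C[Si](C)(C)C | intermediate
17 | lithium ate complex of lithiated carbamate 16 with boronate 13 | [Li+].C=C1[C@H](C)CCC[C@]1(C)CC[B-]1(OC(C)(C)C(C)(C)O1)[C@](C)(OC(=O)N(C(C)C)C(C)C)C#C[Si](C)(C)C | intermediate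
18 | 2-[(3R)-5-[(1R,3R)-1,3-dimethyl-2-methylidenecyclohexyl]-3-methyl-1-(trimethylsilyl)pent-1-yn-3-yl]-4,4,5,5-tetramethyl-1,3,2-dioxaborolane | C=C1[C@H](C)CCC[C@]1(C)CC[C@@](B1OC(C)(C)C(C)(C)O1)(C)C#C[Si](C)(C)C | intermediate
19 | (3S)-5-[(1R,3R)-1,3-dimethyl-2-methylidenecyclohexyl]-3-methyl-1-(trimethylsilyl)pent-1-yn-3-ol | C=C1[C@H](C)CCC[C@]1(C)CC[C@@](O)(C)C#C[Si](C)(C)C | intermediate
20 | (3S)-5-[(1R,3R)-1,3-dimethyl-2-methylidenecyclohexyl]-3-methylpent-1-yn-3-ol | C=C1[C@H](C)CCC[C@]1(C)CC[C@@](O)(C)C#C | intermediate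
21 | 5-bromo-2,4-dimethoxybenzaldehyde | O=Cc1cc(Br)c(OC)cc1OC | starting material
22 | 5-bromo-2,4-dimethoxyphenyl formate | O=COc1cc(Br)c(OC)cc1OC | intermediate
23 | 5-bromo-2,4-dimethoxyphenol | Oc1cc(Br)c(OC)cc1OC | intermediate
24 | 3-bromo-2-iodo-4,6-dimethoxyphenol | Oc1c(I)c(Br)c(OC)cc1OC | intermediate
25 | (3-bromo-2-iodo-4,6-dimethoxyphenoxy)tri(propan-2-yl)silane | CC(C)[Si](Oc1c(I)c(Br)c(OC)cc1OC)(C(C)C)C(C)C | intermediate
26 | (3S)-1-{2-bromo-3,5-dimethoxy-6-[tri(propan-2-yl)silyloxy]phenyl}-5-[(1R,3R)-1,3-dimethyl-2-methylidenecyclohexyl]-3-methylpent-1-yn-3-ol | C=C1[C@H](C)CCC[C@]1(C)CC[C@@](O)(C)C#Cc1c(Br)c(OC)cc(OC)c1O[Si](C(C)C)(C(C)C)C(C)C | intermediate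
27 | (1Z,3S)-1-{2-bromo-3,5-dimethoxy-6-[tri(propan-2-yl)silyloxy]phenyl}-5-[(1R,3R)-1,3-dimethyl-2-methylidenecyclohexyl]-3-methylpent-1-en-3-ol | C=C1[C@H](C)CCC[C@]1(C)CC[C@@](O)(C)/C=C\c1c(Br)c(OC)cc(OC)c1O[Si](C(C)C)(C(C)C)C(C)C | intermediate
28 | {[(2S)-2-{2-[(1R,3R)-1,3-dimethyl-2-methylidenecyclohexyl]ethyl}-6,8-dimethoxy-2-methyl-2H-chromen-5-yl]oxy}tri(propan-2-yl)silane | C=C1[C@H](C)CCC[C@]1(C)CC[C@@]1(C)C=Cc2c(O[Si](C(C)C)(C(C)C)C(C)C)c(OC)cc(OC)c2O1 | intermediate
29 | metachromin B, (2S)-2-{2-[(1R,3R)-1,3-dimethyl-2-methylidenecyclohexyl]ethyl}-6,8-dimethoxy-2-methyl-2H-chromen-5-ol | C=C1[C@H](C)CCC[C@]1(C)CC[C@@]1(C)C=Cc2c(O)c(OC)cc(OC)c2O1 | target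

**Count**

Total steps: 17. Longest linear sequence: 13 steps (from 1 to 29 through steps 1–7, 9, 10 and 14–17).

**Steps most likely to fail**

Step 6. The carbopalladation may discriminate poorly between the two faces of the trisubstituted alkene, so that the quaternary centre forms in part with the wrong relative configuration. Palladium hydride may also re-add and move the exocyclic double bond into the ring, which would erase the C3 stereocentre. The fallback sets out from 11. LiN(iPr)2 (2.2 equiv, THF, −78 °C) should eliminate triflate and give the enyne (3R,7Z)-3,7-dimethylnon-7-en-1-yne F1. An Alder-ene-type cycloisomerisation of F1 with Pd(OAc)2 and PPh3 in toluene at 60–80 °C passes a hydrogen from the allylic methyl group to the alkyne terminus through a palladacycle, without base and without an alkenylpalladium triflate. It should give the same 1,4-diene and come back to the route at 12.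

Step 9. The lithiated propargylic carbamate may lose its configuration before it is trapped, boron may be attacked through the alkyne terminus to give an allenyl boronate, or the 1,2-shift may be slow. The fallback sets out from 12 and uses reagent-controlled epoxidation instead. Hydroboration with 9-BBN gives the borane 9-{2-[(1S,3R)-1,3-dimethyl-2-methylidenecyclohexyl]ethyl}-9-borabicyclo[3.3.1]nonane F2. This is coupled in the same flask (PdCl2(dppf), Cs2CO3, DMF/H2O) with the known reagent (Z)-3-iodobut-2-en-1-ol to the allylic alcohol (2Z)-5-[(1R,3R)-1,3-dimethyl-2-methylidenecyclohexyl]-3-methylpent-2-en-1-ol F3. Sharpless asymmetric epoxidation (Ti(OiPr)4, D-(−)-diethyl tartrate, t-BuOOH, CH2Cl2, −20 °C) should set the tertiary C–O centre in the epoxy alcohol [(2R,3S)-3-{2-[(1R,3R)-1,3-dimethyl-2-methylidenecyclohexyl]ethyl}-3-methyloxiran-2-yl]methanol F4. An Appel reaction (PPh3, CCl4) gives the epoxy chloride (2S,3S)-2-(chloromethyl)-3-{2-[(1R,3R)-1,3-dimethyl-2-methylidenecyclohexyl]ethyl}-3-methyloxirane F5. n-BuLi (3 equiv, THF, −30 °C) opens the epoxide by elimination and then removes HCl, which should give the tertiary propargylic alcohol and come back to the route at 20.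

Step 16. Oxidative addition into the hindered, electron-rich aryl bromide may be slow, the palladium tertiary alkoxide may fragment by β-carbon elimination, or the bromide may simply be reduced. The fallback sets out from 20 and makes the aryl ether bond first. The potassium alkoxide of 20 (KN(SiMe3)2, THF, −78 → 0 °C) is added in conjugate fashion to the quinone monoketal 2,4,4-trimethoxycyclohexa-2,5-dien-1-one F6, which is made from 2,4-dimethoxyphenol with PhI(OAc)2 in MeOH. Loss of methanol rearomatises the adduct to the aryl propargyl ether 5-{[(3S)-5-[(1R,3R)-1,3-dimethyl-2-methylidenecyclohexyl]-3-methylpent-1-yn-3-yl]oxy}-2,4-dimethoxyphenol F7. Gold-catalysed 6-endo-dig hydroarylation (Ph3PAuNTf2, CH2Cl2, rt) at the only free position ortho to the ether oxygen then closes the pyran ring by C–C bond formation. This should give the free phenol directly and come back to the route at 29; the conjugate addition of a tertiary alkoxide is the less precedented part.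

**Further compounds**

F1 | step 6 | (3R,7Z)-3,7-dimethylnon-7-en-1-yne | C/C=C(/C)CCC[C@@H](C)C#C
F2 | step 9 | 9-{2-[(1S,3R)-1,3-dimethyl-2-methylidenecyclohexyl]ethyl}-9-borabicyclo[3.3.1]nonane | C=C1[C@H](C)CCC[C@]1(C)CCB1C2CCCC1CCC2
F3 | step 9 | (2Z)-5-[(1R,3R)-1,3-dimethyl-2-methylidenecyclohexyl]-3-methylpent-2-en-1-ol | C=C1[C@H](C)CCC[C@]1(C)CC/C(C)=C\CO
F4 | step 9 | [(2R,3S)-3-{2-[(1R,3R)-1,3-dimethyl-2-methylidenecyclohexyl]ethyl}-3-methyloxiran-2-yl]methanol | C=C1[C@H](C)CCC[C@]1(C)CC[C@]1(C)O[C@@H]1CO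
F5 | step 9 | (2S,3S)-2-(chloromethyl)-3-{2-[(1R,3R)-1,3-dimethyl-2-methylidenecyclohexyl]ethyl}-3-methyloxirane | C=C1[C@H](C)CCC[C@]1(C)CC[C@]1(C)O[C@@H]1CCl
F6 | step 16 | 2,4,4-trimethoxycyclohexa-2,5-dien-1-one | COC1=CC(OC)(OC)C=CC1=O
F7 | step 16 | 5-{[(3S)-5-[(1R,3R)-1,3-dimethyl-2-methylidenecyclohexyl]-3-methylpent-1-yn-3-yl]oxy}-2,4-dimethoxyphenol | C=C1[C@H](C)CCC[C@]1(C)CC[C@@](Oc1cc(O)c(OC)cc1OC)(C)C#C
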